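Compound numbers refer to the compound list after the steps.

## Analysis of the target

The target (43) is a prodelphinidin trimer, epigallocatechin-(4β→8)-epigallocatechin 3-O-gallate-(4β→8)-epigallocatechin. It consists of three 2,3-cis flavan-3-ol units joined by two bonds from C4 of the upper unit to C8 of the unit below, with a galloyl ester on O3 of the middle unit. There are eight stereocentres: C2 and C3 of each unit (all 2R,3R, aryl and oxygen cis) and C4 of the top and middle units, each trans to the neighbouring C3 oxygen. The free compound carries twenty hydroxyl groups on three pyrogallol B rings, three phloroglucinol A rings and the galloyl group, so it is sensitive to air and base. The C4–C8 bonds are doubly benzylic and ionise in acid, the ester is labile to alkoxide and hydride, and C2 epimerises in base once the 4′-phenol is free. The usual difficulty is the interflavan bond: a flavan-4-yl cation can attack C8 or C6 of a phloroglucinol ring, and the electrophilic unit can oligomerise. The strategy rests on ring A of the bottom unit, a hexasubstituted phloroglucinol ring whose C8a oxygen lies between C8 (bonded to C4 of the middle unit) and C4a (bonded to the C4 methylene), with oxygen at C7 and C5 and hydrogen at C6. A vinylketene–ynol ether benzannulation gives exactly this pattern: the ketene oxygen ends between the two carbon substituents, so the 4→8 connection is fixed by the position of an alkyne and not by the selectivity of an aromatic substitution.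

## Retrosynthetic reasoning

43 from 42. The last operation only removes the nineteen benzyl ethers of 42 by hydrogenolysis (O7 of the bottom unit is already free). The pyrogallol rings stay masked until the end, and neutral conditions spare the ester and the interflavan bonds.

42 from 41, and 41 from 40. The O1–C2 bond of the bottom ring C is cut. The C8a oxygen is the one oxygen of the new ring A that arrives unprotected, and C2 is a secondary benzylic carbinol, so a dehydrative closure with inversion at C2 is possible. Inversion means the open chain of 41 must be erythro (2S,3R in flavan numbering) to give the 2R,3R cis unit. O5 has to stay benzylated so that only the C8a hydroxyl, and not the equally ortho C5 oxygen, can reach C2. The triol 41 comes from 40 by removal of the two silyl groups.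

40 from 13 and 35. Three bonds of the bottom ring A are cut: C8–C8a, C6–C7 and C4a–C8a. This splits the molecule into the siloxyalkyne 13, which holds the complete top and middle units, and the small cyclobutenone 35, which holds the bottom B ring and C2/C3. The forward reaction must join ketene 36 and the ynol ether in one orientation, create no stereocentre, and run under neutral conditions that the ester, the silyl ynol ether and eight stereocentres survive.

13 from 10, and 10 from 9. The siloxyalkyne is the most sensitive group of the route and is made last, from the terminal alkyne 10 by oxidation of its acetylide 11 to the ynolate 12 and O-silylation. Alkyne 10 comes from the C-silyl alkyne 9, which carries the alkyne masked through the Lewis-acid coupling.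

9 from 6 and 8. The bond from C4 of the top unit to C8 of the middle unit is cut, and is formed by the cationic flavan coupling between electrophile 8 and nucleophile 6. The alkyne is put on the monomer before this coupling, so no dimer has to be oxidised selectively at one of two C4 positions.

6 from 4. The C4–C(sp) bond of 6 is cut. In the forward direction C4 of the perbenzylated gallate 4 is oxidised to the C4 ether 5, which is ionised and captured by an alkynylboron reagent trans to the C3 ester.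

4 from 2 and 3. The ester C–O bond is cut, so the galloyl group arrives as the acid 3 on the one free hydroxyl of the pentabenzyl ether 2. Acylating a single secondary alcohol is cleaner than alkylating eight phenols under base next to a labile ester, and it makes 2 the common intermediate for two of the three flavan units.

8 from 2, and 2 from 1. The C4–O bond of 8 is cut back to the hexabenzyl ether 7, which comes from 2 by benzylation of O3. Compound 2 is the pentabenzyl ether of natural 1, which therefore supplies C2 and C3 of both the top and the middle unit.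

35 from 27 and 32. The C1–C2 and C3–C4 bonds of the cyclobutenone are cut, which gives ketene 34 (from acid 27 through chloride 33) and benzyloxyethyne 32. The ynol ether 32 is made from 28 through 29.

27 from 14 and 19. Acid 27 comes from alkene 23 by hydroboration and oxidation (25, 26). The erythro relation in 23 is set in 22 by chelation-controlled reduction of the α-benzyloxy ketone 21. A syn-selective glycolate aldol would give the threo series, which on closure with inversion would lead to the 2,3-trans unit, so that disconnection is not used. Ketone 21 is cut at the aryl–carbonyl bond into aryllithium 20 (from 19) and the Weinreb amide 18. The single stereocentre of 18 is set by auxiliary-controlled allylation of 15 (through 16 to 17), made from 14.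

## Alternatives that were turned down

Alternative 1: an aryne relay that closes the bottom ring C and forms C8–C4 in one flask. The O1–C8a bond and the bond from C8 to the future middle C4 are cut. In the forward step iPrMgCl·LiCl deprotonates the C2 carbinol and exchanges a C8 iodide. Loss of a C8a sulfonate gives the C8–C8a aryne, the tethered alkoxide adds at C8a, and the resulting C8 arylmagnesium adds to an aldehyde, giving carbinol A1 as a pair of epimers. In its favour, two bonds form at once, and the O–aryl bond forms with retention at C2, so the side chain can be threo and comes from a plain asymmetric dihydroxylation of an E-alkene. On that point it is stronger than the chosen route, which needs the erythro chain and an inversion. Against it, A1 contains only a methoxymethyl-protected salicyl fragment in place of the middle unit. Ring C of the middle unit, with its aryl group, its gallate and the three stereocentres C2, C3 and C4, would have to be built afterwards around a diaryl carbinol of mixed configuration, on a molecule that already carries two flavan units. The aryne must also be captured by a secondary benzylic alkoxide faster than by the Grignard reagent, and a di-ortho-oxygenated arylmagnesium must add to a di-ortho-substituted, electron-rich aldehyde. The chosen strategy takes ring C of the middle unit, with C2 and C3, from natural 1, adds the ester by one acylation and needs three steps after its key step. What it offers in place of the easier threo chain is that only C4 of the middle unit has to be set, by substrate control trans to O3.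

Alternative 2: an iminium-catalysed phenol–enal annulation that sets C4 of the top unit. The C4–C4a and O1–C2 bonds of the top ring C are cut. A diarylprolinol silyl ether forms the iminium ion of an acrolein attached to C8 of the middle unit, phenol A3 adds through its ortho carbon to the β-carbon, and its hydroxyl closes onto the former aldehyde carbon to give lactol A2. In its favour, the C4 stereocentre is under catalyst control and the top ring A is attached without a cationic coupling; in principle this is a stronger control of C4 than substrate control. Against it, A2 lacks the C2 aryl group and the C3 oxygen of the top unit. Arylation of the lactol carbon and oxidation at C3 with 2,3-cis and 3,4-trans control would be needed as late steps on a trimer-sized ester. The enal sits between two ortho oxygen substituents, is twisted out of conjugation and shielded, and the catalyst has to override six resident stereocentres. The middle–bottom bond would also have to be made first by a conventional coupling, so the regiochemical problem of the bottom unit stays. The chosen strategy uses 1 with C2 and C3 in place; the top C4 is not a real problem in the 2,3-cis series, where attack trans to O3 is reliable.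

Alternative 3: an epoxy-arene cyclisation that closes the bottom ring C at C4–C4a. BF3·OEt2 in hexafluoroisopropanol activates a terminal epoxide on an aryl ether side chain, and the free ortho carbon C4a attacks the CH2 terminus to give A4, which has a free 3-OH and a C6 bromide as blocking group. In its favour, O1–C2 and C3–O are in place before the closure, so no substitution at a benzylic carbon is needed; this is more secure stereochemically than the inversion in the chosen route. The free 3-OH arrives directly and the bromide would leave in the final hydrogenolysis. Against it, the conditions are those that ionise the C4–C8 interflavan bonds and the benzylic C2–O1 ether of electron-rich flavans. Attack at the primary epoxide carbon (6-endo) competes with attack at the secondary carbon (a dihydrobenzofuran) and with epoxide rearrangement. The precursor needs the fully substituted ring A with the middle unit already on C8, a bromine at C6 and a hindered secondary benzylic aryl ether, so the 4→8 bond still has to come from a classical coupling with its C6/C8 question. The end game is of similar length; the chosen strategy makes the arene and the 4→8 bond together, with no blocking group and under neutral thermal conditions.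

Key step: step 21

Assumption: 3,4,5-tris(benzyloxy)benzoic acid (3) and 5-bromo-1,2,3-tris(benzyloxy)benzene (19) are taken as purchasable building blocks, and the double-bond geometries of the transient ketenes 36 and 38 are left open because they are lost on aromatisation.

## Steps

Step 1
Reactants: 1 (−)-epigallocatechin
Product: 2 5,7,3′,4′,5′-penta-O-benzyl-epigallocatechin (free 3-OH)
Conditions: BnBr, K2CO3, DMF, 0 → 25 °C, Ar
Reagents that add atoms: benzyl bromide, BrCc1ccccc1
Why: Williamson O-benzylation of the five phenols; the secondary 3-OH is not deprotonated by carbonate and stays free, and oxygen is excluded to protect the pyrogallol ring until it is capped.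

Step 2
Reactants: 2 5,7,3′,4′,5′-penta-O-benzyl-epigallocatechin, 3 3,4,5-tris(benzyloxy)benzoic acid
Product: 4 octa-O-benzyl-epigallocatechin 3-O-gallate
Conditions: DCC, DMAP (cat.), CH2Cl2, 0 → 25 °C
Reagents that add atoms: none
Why: Steglich esterification: the O-acylisourea of 3 is passed on by DMAP as an acylpyridinium ion to the axial 3-OH, the only free hydroxyl of 2. No bond to a stereocentre is broken, so C2 and C3 keep their configuration.

Step 3
Reactants: 4 octa-O-benzyl-epigallocatechin 3-O-gallate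
Product: 5 4β-(2-ethoxyethoxy)-octa-O-benzyl-epigallocatechin 3-O-gallate (2,3-cis, 3,4-trans)
Conditions: DDQ, 2-ethoxyethanol, CH2Cl2, 25 °C
Reagents that add atoms: 2-ethoxyethanol, CCOCCO
Why: DDQ abstracts hydride from C4, the benzylic position activated by the ortho and para ether oxygens of ring A (oxidative benzylic etherification), and the alcohol adds anti to the C3 ester to give the 3,4-trans ether; a minor C4 epimer would be equally usable because C4 is ionised again in step 4.

Step 4
Reactants: 5 4β-(2-ethoxyethoxy)-octa-O-benzyl-epigallocatechin 3-O-gallate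
Product: 6 4β-[(trimethylsilyl)ethynyl]-octa-O-benzyl-epigallocatechin 3-O-gallate (2,3-cis, 3,4-trans)
Conditions: K[Me3SiC≡CBF3] (3 equiv), BF3·OEt2, CH2Cl2/MeCN, −40 → 0 °C
Reagents that add atoms: potassium trifluoro[(trimethylsilyl)ethynyl]borate, C[Si](C)(C)C#C[B-](F)(F)F.[K+]
Why: BF3 converts the trifluoroborate into the alkynyldifluoroborane, which ionises the C4 ether and hands the alkynyl group to the benzylic carbon (Lewis-acid-mediated alkynyltrifluoroborate substitution of benzylic ethers). Attack anti to the C3 gallate, which can also shield the cis face as a bridging acyloxonium ion, sets the new C4 stereocentre trans to O3 (4β).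

Step 5
Reactants: 2 5,7,3′,4′,5′-penta-O-benzyl-epigallocatechin
Product: 7 3,5,7,3′,4′,5′-hexa-O-benzyl-epigallocatechin
Conditions: NaH, BnBr, Bu4NI (cat.), DMF, 0 °C
Reagents that add atoms: benzyl bromide, BrCc1ccccc1
Why: Williamson benzylation of the axial 3-alkoxide; with every phenol already capped no phenoxide can open ring C, so C2 keeps its configuration.

Step 6
Reactants: 7 3,5,7,3′,4′,5′-hexa-O-benzyl-epigallocatechin
Product: 8 4β-(2-ethoxyethoxy)-hexa-O-benzyl-epigallocatechin (2,3-cis, 3,4-trans)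
Conditions: DDQ, 2-ethoxyethanol, CH2Cl2, 25 °C
Reagents that add atoms: 2-ethoxyethanol, CCOCCO
Why: Same oxidative benzylic etherification as step 3; the alcohol enters trans to the C3 benzyloxy group.

Step 7
Reactants: 8 4β-(2-ethoxyethoxy)-hexa-O-benzyl-epigallocatechin, 6 4β-[(trimethylsilyl)ethynyl]-octa-O-benzyl-epigallocatechin 3-O-gallate
Product: 9 hexa-O-benzyl-epigallocatechin-(4β→8)-{4β-[(trimethylsilyl)ethynyl]-octa-O-benzyl-epigallocatechin 3-O-gallate}
Conditions: Me3SiOTf (cat.), CH2Cl2, −78 °C, 6 in excess (2.5 equiv, excess recovered)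
Reagents that add atoms: none
Why: Me3SiOTf ionises the C4 ether of 8 and C8 of ring A of 6 captures the benzylic carbon (Friedel–Crafts-type flavan-4-yl coupling). Approach anti to the C3 benzyloxy group sets the top C4 stereocentre as 4β, C8 is the more nucleophilic free position of 6, and the excess of 6 suppresses self-condensation of 8.

Step 8
Reactants: 9 protected dimer with C-silyl alkyne
Product: 10 hexa-O-benzyl-epigallocatechin-(4β→8)-(4β-ethynyl-octa-O-benzyl-epigallocatechin 3-O-gallate)
Conditions: Bu4NF, AcOH, THF, 0 °C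
Reagents that add atoms: none
Why: Fluoride-induced cleavage of the C(sp)–Si bond; acetic acid keeps the medium non-basic, so the gallate and the aryl ethers are untouched.

Step 9
Reactants: 10 protected dimer with terminal alkyne
Product: 13 hexa-O-benzyl-epigallocatechin-(4β→8)-{4β-[(triisopropylsilyloxy)ethynyl]-octa-O-benzyl-epigallocatechin 3-O-gallate}, via lithium acetylide 11 (not isolated), via lithium ynolate 12 (not isolated)
Conditions: LiN(SiMe3)2 (2.2 equiv), THF, −78 °C; t-BuOOH (1.0 equiv), −78 → 0 °C; iPr3SiOTf, −78 °C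
Reagents that add atoms: tert-butyl hydroperoxide, CC(C)(C)OO; triisopropylsilyl trifluoromethanesulfonate, CC(C)[Si](C(C)C)(C(C)C)OS(=O)(=O)C(F)(F)F
Why: The amide base forms acetylide 11 and lithium tert-butyl peroxide, the acetylide is oxidised at carbon to ynolate 12 (acetylide-to-ynolate oxidation), and the bulky silyl triflate silylates the ynolate on oxygen. The hindered, electron-rich benzoate has no α-hydrogen and should resist the amide at low temperature, and the trans-diaxial C3–O and C4 bonds keep the ynolate carbon away from the ester carbonyl.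

Step 10
Reactants: 14 (S)-4-benzyloxazolidin-2-one
Product: 15 (S)-4-benzyl-3-[(benzyloxy)acetyl]oxazolidin-2-one
Conditions: n-BuLi, THF, −78 °C; BnOCH2COCl, −78 → 0 °C
Reagents that add atoms: (benzyloxy)acetyl chloride, O=C(Cl)COCc1ccccc1
Why: N-acylation of the lithiated oxazolidinone, the standard entry to an Evans glycolate imide.

Step 11
Reactants: 15 (S)-4-benzyl-3-[(benzyloxy)acetyl]oxazolidin-2-one
Product: 17 (S)-4-benzyl-3-[(2R)-2-(benzyloxy)pent-4-enoyl]oxazolidin-2-one, via sodium enolate 16 (not isolated)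
Conditions: NaN(SiMe3)2, THF, −78 °C; allyl iodide, −78 → −45 °C
Reagents that add atoms: allyl iodide, C=CCI
Why: Evans alkylation: the chelated Z-enolate 16 is allylated on the face opposite the benzyl group of the auxiliary, which sets the R centre that becomes C3 of the bottom unit.

Step 12
Reactants: 17 (S)-4-benzyl-3-[(2R)-2-(benzyloxy)pent-4-enoyl]oxazolidin-2-one
Product: 18 (2R)-2-(benzyloxy)-N-methoxy-N-methylpent-4-enamide
Conditions: MeNHOMe·HCl, AlMe3, CH2Cl2, −10 → 25 °C
Reagents that add atoms: N,O-dimethylhydroxylamine hydrochloride, CNOC.Cl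
Why: Transamination of the exocyclic imide carbonyl by the aluminium amide gives the Weinreb amide and returns the auxiliary; the non-basic conditions leave the α-centre unchanged.

Step 13
Reactants: 19 5-bromo-1,2,3-tris(benzyloxy)benzene, 18 (2R)-2-(benzyloxy)-N-methoxy-N-methylpent-4-enamide
Product: 21 (2R)-2-(benzyloxy)-1-[3,4,5-tris(benzyloxy)phenyl]pent-4-en-1-one, via aryllithium 20 (not isolated)
Conditions: 19, n-BuLi, THF, −78 °C; then 18, −78 → 0 °C
Reagents that add atoms: none
Why: Bromine–lithium exchange and acylation of the aryllithium by the Weinreb amide; the chelated tetrahedral adduct persists until quench, which prevents over-addition and enolisation, so the α-benzyloxy centre is retained.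

Step 14
Reactants: 21 (2R)-2-(benzyloxy)-1-[3,4,5-tris(benzyloxy)phenyl]pent-4-en-1-one
Product: 22 (1S,2R)-2-(benzyloxy)-1-[3,4,5-tris(benzyloxy)phenyl]pent-4-en-1-ol (erythro)
Conditions: Zn(BH4)2, Et2O, −20 → 0 °C
Reagents that add atoms: none
Why: Chelation-controlled reduction: zinc bridges the ketone and benzyl ether oxygens and hydride is delivered to the carbonyl face anti to the allyl group, which should give the erythro (1S,2R) alcohol.

Step 15
Reactants: 22 (1S,2R)-2-(benzyloxy)-1-[3,4,5-tris(benzyloxy)phenyl]pent-4-en-1-ol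
Product: 23 tert-butyl{[(1S,2R)-2-(benzyloxy)-1-[3,4,5-tris(benzyloxy)phenyl]pent-4-en-1-yl]oxy}dimethylsilane
Conditions: t-BuMe2SiOTf, 2,6-lutidine, CH2Cl2, −78 → 0 °C
Reagents that add atoms: tert-butyldimethylsilyl trifluoromethanesulfonate, CC(C)(C)[Si](C)(C)OS(=O)(=O)C(F)(F)F
Why: Silylation of the hindered benzylic alcohol with the silyl triflate and a non-nucleophilic base; this differentiates the benzylic oxygen (later leaving group) from O3 (benzyl until the end).

Step 16
Reactants: 23 silyl ether of the erythro pentenol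
Product: 25 (4R,5S)-4-(benzyloxy)-5-[(tert-butyldimethylsilyl)oxy]-5-[3,4,5-tris(benzyloxy)phenyl]pentan-1-ol, via alkylborane 24 (not isolated)
Conditions: 9-BBN, THF, 0 → 25 °C; NaOH, H2O2, 0 °C
Reagents that add atoms: hydrogen peroxide, OO
Why: Anti-Markovnikov hydroboration of the terminal alkene and oxidation of the C–B bond; the silyl ether tolerates the brief alkaline peroxide treatment.

Step 17
Reactants: 25 (4R,5S)-4-(benzyloxy)-5-[(tert-butyldimethylsilyl)oxy]-5-[3,4,5-tris(benzyloxy)phenyl]pentan-1-ol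
Product: 27 (4R,5S)-4-(benzyloxy)-5-[(tert-butyldimethylsilyl)oxy]-5-[3,4,5-tris(benzyloxy)phenyl]pentanoic acid, via aldehyde 26 (not isolated)
Conditions: TEMPO (cat.), PhI(OAc)2, MeCN/H2O, 25 °C
Reagents that add atoms: water, O
Why: Oxoammonium oxidation of the primary alcohol to aldehyde 26 and, through its hydrate, to the acid; benzyl and silyl ethers are stable to this oxidant.

Step 18
Reactants: 28 trichloroethylene
Product: 29 benzyl (E)-1,2-dichlorovinyl ether
Conditions: BnOH, KH, THF, −50 → 25 °C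
Reagents that add atoms: benzyl alcohol, OCc1ccccc1
Why: The alkoxide eliminates HCl from trichloroethylene and adds anti to the resulting dichloroethyne, the established route to 1,2-dichlorovinyl ethers.

Step 19
Reactants: 29 benzyl (E)-1,2-dichlorovinyl ether
Product: 32 benzyloxyethyne, via benzyloxychloroethyne 30 (not isolated), via lithium benzyloxyacetylide 31 (not isolated)
Conditions: n-BuLi (2.1 equiv), Et2O, −78 °C; MeOH, −78 °C; kept as a cold Et2O solution
Reagents that add atoms: none
Why: Deprotonation and β-elimination give 30, chlorine–lithium exchange gives acetylide 31, and protonation gives the terminal ynol ether; it is kept cold because benzyl alkynyl ethers rearrange sigmatropically on warming.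

Step 20
Reactants: 27 (4R,5S)-pentanoic acid, 32 benzyloxyethyne
Product: 35 3-(benzyloxy)-4-[(2R,3S)-2-(benzyloxy)-3-[(tert-butyldimethylsilyl)oxy]-3-[3,4,5-tris(benzyloxy)phenyl]propyl]cyclobut-2-en-1-one (ring C4 epimers), via acid chloride 33 (not isolated), via ketene 34 (not isolated)
Conditions: 1-chloro-N,N,2-trimethylprop-1-en-1-amine, CH2Cl2, 0 °C; then 32 (3 equiv), Et3N (slow addition), CH2Cl2, 0 → 25 °C
Reagents that add atoms: none
Why: The chloroenamine gives acid chloride 33 without acid, Et3N dehydrochlorinates it to ketene 34, and the ketene is trapped in a [2+2] cycloaddition in which its carbonyl carbon bonds to the unsubstituted, nucleophilic carbon of the ynol ether. This gives the 3-alkoxy-4-substituted cyclobutenone; the new ring stereocentre is uncontrolled and is lost in step 21.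

Step 21
Reactants: 13 siloxyalkyne dimer, 35 3-benzyloxy-4-substituted cyclobutenone
Product: 40 protected trimer precursor in which C4 of the middle unit carries the new bottom ring A (free C8a–OH, C7–OSi(iPr)3, C6–H, C5–OBn, C4a bearing the (2R,3S)-2-(benzyloxy)-3-[(tert-butyldimethylsilyl)oxy]-3-[3,4,5-tris(benzyloxy)phenyl]propyl chain), via vinylketene 36 (not isolated), via alkenylcyclobutenone 37 (not isolated), via dienylketene 38 (not isolated), via cyclohexadienone 39 (not isolated)
Conditions: 35 (1.5–2 equiv), toluene, 80 → 110 °C, Ar, sealed tube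
Reagents that add atoms: none
Why: Heating opens 35 by 4π electrocyclic ring opening to the (2-benzyloxyvinyl)ketene 36, whose carbonyl carbon is attacked by the nucleophilic β-carbon of the siloxyalkyne 13 in a [2+2] cycloaddition that gives the alkenylcyclobutenone 37 (new C8–C8a and C6–C7 bonds). Compound 37 opens again (4π) to the dienylketene 38, which closes by 6π electrocyclisation to cyclohexadienone 39 (new C4a–C8a bond) and tautomerises to phenol 40. This is the Danheiser benzannulation, known for cyclobutenones with triisopropylsiloxyalkynes, including alkynes that carry a branched carbon. Ring A of the bottom unit is therefore closed by a 6π electrocyclisation after a [2+2] step. No stereocentre is created: the ring C4 centre of 35 disappears on ring opening and the eight defined stereocentres of 13 and 35 are spectators under neutral thermal conditions. The selectivity needed is the orientation of ketene and ynol ether, and it follows from their polarity (electrophilic ketene carbon, oxygen-stabilised positive charge at the silyloxy carbon). The former ketene oxygen thus becomes the free C8a hydroxyl between C8 and C4a, the siloxy oxygen O7 and the benzyloxy oxygen O5, and no C6/C8 choice arises. The alkyne is the only ketenophile in 13, and the excess of 35 makes up for vinylketene lost by dimerisation.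

Step 22
Reactants: 40 protected trimer precursor with two silyl ethers
Product: 41 triol with free C7–OH, C8a–OH and benzylic C2–OH on the open bottom unit (C2 S, C3 R)
Conditions: Bu4NF, AcOH, THF, 0 → 40 °C
Reagents that add atoms: none
Why: Fluoride cleaves the aryl triisopropylsilyl ether and the benzylic tert-butyldimethylsilyl ether; buffering with acetic acid avoids free phenoxide, so the gallate neither migrates nor is cleaved.

Step 23
Reactants: 41 triol
Product: 42 nonadeca-O-benzyl trimer with closed bottom ring C (2R,3R, 2,3-cis) and free bottom C7–OH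
Conditions: PPh3, DIAD, THF (0.01 M), 0 → 25 °C
Reagents that add atoms: none
Why: Mitsunobu etherification: the alkoxyphosphonium ion of the only free alcohol is displaced by the C8a phenoxide (6-exo-tet) with inversion, which turns the 2S carbinol into the 2R centre cis to the C3 benzyloxy group. The C7 phenol cannot reach C2 and O5 is benzylated, so only one ring can form. The 3,4,5-trialkoxyphenyl group stabilises a benzylic cation only weakly, because its para oxygen is twisted out of conjugation, which favours the SN2 path.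

Step 24
Reactants: 42 nonadeca-O-benzyl trimer
Product: 43 epigallocatechin-(4β→8)-epigallocatechin 3-O-gallate-(4β→8)-epigallocatechin (target)
Conditions: H2 (1 atm), Pd(OH)2/C, THF/MeOH/H2O, 25 °C; filtration under Ar, lyophilisation
Reagents that add atoms: none
Why: Hydrogenolysis of the nineteen benzyl ethers under neutral conditions, which leave the interflavan bonds, the ester and the 2,3-cis centres intact.

## Compound list

1 | (−)-epigallocatechin | Oc1cc(O)c2c(c1)O[C@H](c1cc(O)c(O)c(O)c1)[C@H](O)C2 | starting material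
2 | 5,7,3′,4′,5′-penta-O-benzyl-epigallocatechin | O(Cc5ccccc5)c1cc(OCc5ccccc5)c2c(c1)O[C@H](c6cc(OCc5ccccc5)c(OCc5ccccc5)c(OCc5ccccc5)c6)[C@H](O)C2 | intermediate
3 | 3,4,5-tris(benzyloxy)benzoic acid | OC(=O)c1cc(OCc2ccccc2)c(OCc2ccccc2)c(OCc2ccccc2)c1 | starting material
4 | octa-O-benzyl-epigallocatechin 3-O-gallate | O=C(O[C@@H]1Cc2c(OCc5ccccc5)cc(OCc5ccccc5)cc2O[C@@H]1c6cc(OCc5ccccc5)c(OCc5ccccc5)c(OCc5ccccc5)c6)c7cc(OCc5ccccc5)c(OCc5ccccc5)c(OCc5ccccc5)c7 | intermediate
5 | 4β-(2-ethoxyethoxy)-octa-O-benzyl-epigallocatechin 3-O-gallate | O=C(O[C@@H]1[C@@H](OCCOCC)c2c(OCc5ccccc5)cc(OCc5ccccc5)cc2O[C@@H]1c6cc(OCc5ccccc5)c(OCc5ccccc5)c(OCc5ccccc5)c6)c7cc(OCc5ccccc5)c(OCc5ccccc5)c(OCc5ccccc5)c7 | intermediate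
6 | 4β-[(trimethylsilyl)ethynyl]-octa-O-benzyl-epigallocatechin 3-O-gallate | O=C(O[C@@H]1[C@@H](C#C[Si](C)(C)C)c2c(OCc5ccccc5)cc(OCc5ccccc5)cc2O[C@@H]1c6cc(OCc5ccccc5)c(OCc5ccccc5)c(OCc5ccccc5)c6)c7cc(OCc5ccccc5)c(OCc5ccccc5)c(OCc5ccccc5)c7 | intermediate
7 | 3,5,7,3′,4′,5′-hexa-O-benzyl-epigallocatechin | O(Cc5ccccc5)c1cc(OCc5ccccc5)c2c(c1)O[C@H](c6cc(OCc5ccccc5)c(OCc5ccccc5)c(OCc5ccccc5)c6)[C@H](OCc5ccccc5)C2 | intermediate
8 | 4β-(2-ethoxyethoxy)-hexa-O-benzyl-epigallocatechin | CCOCCO[C@H]1c2c(OCc5ccccc5)cc(OCc5ccccc5)cc2O[C@H](c6cc(OCc5ccccc5)c(OCc5ccccc5)c(OCc5ccccc5)c6)[C@@H]1OCc5ccccc5 | intermediate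
9 | hexa-O-benzyl-epigallocatechin-(4β→8)-{4β-[(trimethylsilyl)ethynyl]-octa-O-benzyl-epigallocatechin 3-O-gallate} | O=C(O[C@@H]1[C@@H](C#C[Si](C)(C)C)c2c(OCc5ccccc5)cc(OCc5ccccc5)c([C@H]3c4c(OCc5ccccc5)cc(OCc5ccccc5)cc4O[C@H](c6cc(OCc5ccccc5)c(OCc5ccccc5)c(OCc5ccccc5)c6)[C@@H]3OCc5ccccc5)c2O[C@@H]1c6cc(OCc5ccccc5)c(OCc5ccccc5)c(OCc5ccccc5)c6)c7cc(OCc5ccccc5)c(OCc5ccccc5)c(OCc5ccccc5)c7 | intermediate
10 | hexa-O-benzyl-epigallocatechin-(4β→8)-(4β-ethynyl-octa-O-benzyl-epigallocatechin 3-O-gallate) | O=C(O[C@@H]1[C@@H](C#C)c2c(OCc5ccccc5)cc(OCc5ccccc5)c([C@H]3c4c(OCc5ccccc5)cc(OCc5ccccc5)cc4O[C@H](c6cc(OCc5ccccc5)c(OCc5ccccc5)c(OCc5ccccc5)c6)[C@@H]3OCc5ccccc5)c2O[C@@H]1c6cc(OCc5ccccc5)c(OCc5ccccc5)c(OCc5ccccc5)c6)c7cc(OCc5ccccc5)c(OCc5ccccc5)c(OCc5ccccc5)c7 | intermediate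
11 | lithium acetylide of 10 | O=C(O[C@@H]1[C@@H](C#C[Li])c2c(OCc5ccccc5)cc(OCc5ccccc5)c([C@H]3c4c(OCc5ccccc5)cc(OCc5ccccc5)cc4O[C@H](c6cc(OCc5ccccc5)c(OCc5ccccc5)c(OCc5ccccc5)c6)[C@@H]3OCc5ccccc5)c2O[C@@H]1c6cc(OCc5ccccc5)c(OCc5ccccc5)c(OCc5ccccc5)c6)c7cc(OCc5ccccc5)c(OCc5ccccc5)c(OCc5ccccc5)c7 | intermediate (not isolated)
12 | lithium ynolate derived from 11 | O=C(O[C@@H]1[C@@H](C#CO[Li])c2c(OCc5ccccc5)cc(OCc5ccccc5)c([C@H]3c4c(OCc5ccccc5)cc(OCc5ccccc5)cc4O[C@H](c6cc(OCc5ccccc5)c(OCc5ccccc5)c(OCc5ccccc5)c6)[C@@H]3OCc5ccccc5)c2O[C@@H]1c6cc(OCc5ccccc5)c(OCc5ccccc5)c(OCc5ccccc5)c6)c7cc(OCc5ccccc5)c(OCc5ccccc5)c(OCc5ccccc5)c7 | intermediate (not isolated)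
13 | hexa-O-benzyl-epigallocatechin-(4β→8)-{4β-[(triisopropylsilyloxy)ethynyl]-octa-O-benzyl-epigallocatechin 3-O-gallate} | O=C(O[C@@H]1[C@@H](C#CO[Si](C(C)C)(C(C)C)C(C)C)c2c(OCc5ccccc5)cc(OCc5ccccc5)c([C@H]3c4c(OCc5ccccc5)cc(OCc5ccccc5)cc4O[C@H](c6cc(OCc5ccccc5)c(OCc5ccccc5)c(OCc5ccccc5)c6)[C@@H]3OCc5ccccc5)c2O[C@@H]1c6cc(OCc5ccccc5)c(OCc5ccccc5)c(OCc5ccccc5)c6)c7cc(OCc5ccccc5)c(OCc5ccccc5)c(OCc5ccccc5)c7 | intermediate (key-step precursor)
14 | (S)-4-benzyloxazolidin-2-one | O=C1N[C@@H](Cc2ccccc2)CO1 | starting material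
15 | (S)-4-benzyl-3-[(benzyloxy)acetyl]oxazolidin-2-one | O=C(COCc1ccccc1)N1[C@@H](Cc2ccccc2)COC1=O | intermediate
16 | sodium (Z)-enolate of 15 | [Na]O/C(=C\OCc1ccccc1)N1[C@@H](Cc2ccccc2)COC1=O | intermediate (not isolated)
17 | (S)-4-benzyl-3-[(2R)-2-(benzyloxy)pent-4-enoyl]oxazolidin-2-one | C=CC[C@@H](OCc1ccccc1)C(=O)N1[C@@H](Cc2ccccc2)COC1=O | intermediate
18 | (2R)-2-(benzyloxy)-N-methoxy-N-methylpent-4-enamide | C=CC[C@@H](OCc1ccccc1)C(=O)N(C)OC | intermediate
19 | 5-bromo-1,2,3-tris(benzyloxy)benzene | Brc1cc(OCc2ccccc2)c(OCc2ccccc2)c(OCc2ccccc2)c1 | starting material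
20 | [3,4,5-tris(benzyloxy)phenyl]lithium | [Li]c1cc(OCc2ccccc2)c(OCc2ccccc2)c(OCc2ccccc2)c1 | intermediate (not isolated)
21 | (2R)-2-(benzyloxy)-1-[3,4,5-tris(benzyloxy)phenyl]pent-4-en-1-one | C=CC[C@@H](OCc1ccccc1)C(=O)c1cc(OCc2ccccc2)c(OCc2ccccc2)c(OCc2ccccc2)c1 | intermediate
22 | (1S,2R)-2-(benzyloxy)-1-[3,4,5-tris(benzyloxy)phenyl]pent-4-en-1-ol | C=CC[C@@H](OCc1ccccc1)[C@@H](O)c1cc(OCc2ccccc2)c(OCc2ccccc2)c(OCc2ccccc2)c1 | intermediate
23 | tert-butyl{[(1S,2R)-2-(benzyloxy)-1-[3,4,5-tris(benzyloxy)phenyl]pent-4-en-1-yl]oxy}dimethylsilane | C=CC[C@@H](OCc1ccccc1)[C@@H](O[Si](C)(C)C(C)(C)C)c1cc(OCc2ccccc2)c(OCc2ccccc2)c(OCc2ccccc2)c1 | intermediate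
24 | 9-[(4R,5S)-4-(benzyloxy)-5-[(tert-butyldimethylsilyl)oxy]-5-[3,4,5-tris(benzyloxy)phenyl]pentyl]-9-borabicyclo[3.3.1]nonane | B1(CCC[C@@H](OCc3ccccc3)[C@@H](O[Si](C)(C)C(C)(C)C)c3cc(OCc4ccccc4)c(OCc4ccccc4)c(OCc4ccccc4)c3)C2CCCC1CCC2 | intermediate (not isolated)
25 | (4R,5S)-4-(benzyloxy)-5-[(tert-butyldimethylsilyl)oxy]-5-[3,4,5-tris(benzyloxy)phenyl]pentan-1-ol | OCCC[C@@H](OCc1ccccc1)[C@@H](O[Si](C)(C)C(C)(C)C)c1cc(OCc2ccccc2)c(OCc2ccccc2)c(OCc2ccccc2)c1 | intermediate
26 | (4R,5S)-4-(benzyloxy)-5-[(tert-butyldimethylsilyl)oxy]-5-[3,4,5-tris(benzyloxy)phenyl]pentanal | O=CCC[C@@H](OCc1ccccc1)[C@@H](O[Si](C)(C)C(C)(C)C)c1cc(OCc2ccccc2)c(OCc2ccccc2)c(OCc2ccccc2)c1 | intermediate (not isolated)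
27 | (4R,5S)-4-(benzyloxy)-5-[(tert-butyldimethylsilyl)oxy]-5-[3,4,5-tris(benzyloxy)phenyl]pentanoic acid | OC(=O)CC[C@@H](OCc1ccccc1)[C@@H](O[Si](C)(C)C(C)(C)C)c1cc(OCc2ccccc2)c(OCc2ccccc2)c(OCc2ccccc2)c1 | intermediate
28 | trichloroethylene | ClC=C(Cl)Cl | starting material
29 | benzyl (E)-1,2-dichlorovinyl ether | Cl/C=C(/Cl)OCc1ccccc1 | intermediate
30 | benzyloxychloroethyne | ClC#COCc1ccccc1 | intermediate (not isolated)
31 | lithium benzyloxyacetylide | [Li]C#COCc1ccccc1 | intermediate (not isolated)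
32 | benzyloxyethyne | C#COCc1ccccc1 | intermediate
33 | (4R,5S)-4-(benzyloxy)-5-[(tert-butyldimethylsilyl)oxy]-5-[3,4,5-tris(benzyloxy)phenyl]pentanoyl chloride | ClC(=O)CC[C@@H](OCc1ccccc1)[C@@H](O[Si](C)(C)C(C)(C)C)c1cc(OCc2ccccc2)c(OCc2ccccc2)c(OCc2ccccc2)c1 | intermediate (not isolated)
34 | (4R,5S)-4-(benzyloxy)-5-[(tert-butyldimethylsilyl)oxy]-5-[3,4,5-tris(benzyloxy)phenyl]pent-1-en-1-one (ketene) | O=C=CC[C@@H](OCc1ccccc1)[C@@H](O[Si](C)(C)C(C)(C)C)c1cc(OCc2ccccc2)c(OCc2ccccc2)c(OCc2ccccc2)c1 | intermediate (not isolated)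
35 | 3-(benzyloxy)-4-[(2R,3S)-2-(benzyloxy)-3-[(tert-butyldimethylsilyl)oxy]-3-[3,4,5-tris(benzyloxy)phenyl]propyl]cyclobut-2-en-1-one (ring C4 epimers) | O=C1C=C(OCc5ccccc5)C1C[C@@H](OCc5ccccc5)[C@@H](O[Si](C)(C)C(C)(C)C)c6cc(OCc5ccccc5)c(OCc5ccccc5)c(OCc5ccccc5)c6 | intermediate (key-step precursor)
36 | (6R,7S)-3,6-bis(benzyloxy)-7-[(tert-butyldimethylsilyl)oxy]-7-[3,4,5-tris(benzyloxy)phenyl]hepta-1,3-dien-1-one (vinylketene) | O=C=CC(OCc5ccccc5)=CC[C@@H](OCc5ccccc5)[C@@H](O[Si](C)(C)C(C)(C)C)c6cc(OCc5ccccc5)c(OCc5ccccc5)c(OCc5ccccc5)c6 | intermediate (not isolated)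
37 | [2+2] adduct: 13 with the alkyne turned into a 4-oxo-2-(triisopropylsilyloxy)cyclobut-1-enyl ring whose C3 carries the 1-(benzyloxy)alkenyl chain | O=C(O[C@@H]1[C@@H](C8=C(O[Si](C(C)C)(C(C)C)C(C)C)C(C(OCc5ccccc5)=CC[C@@H](OCc5ccccc5)[C@@H](O[Si](C)(C)C(C)(C)C)c6cc(OCc5ccccc5)c(OCc5ccccc5)c(OCc5ccccc5)c6)C8=O)c2c(OCc5ccccc5)cc(OCc5ccccc5)c([C@H]3c4c(OCc5ccccc5)cc(OCc5ccccc5)cc4O[C@H](c6cc(OCc5ccccc5)c(OCc5ccccc5)c(OCc5ccccc5)c6)[C@@H]3OCc5ccccc5)c2O[C@@H]1c6cc(OCc5ccccc5)c(OCc5ccccc5)c(OCc5ccccc5)c6)c7cc(OCc5ccccc5)c(OCc5ccccc5)c(OCc5ccccc5)c7 | intermediate (not isolated)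
38 | dienylketene from ring opening of 37 | O=C(O[C@@H]1[C@@H](C(=C=O)C(O[Si](C(C)C)(C(C)C)C(C)C)=CC(OCc5ccccc5)=CC[C@@H](OCc5ccccc5)[C@@H](O[Si](C)(C)C(C)(C)C)c6cc(OCc5ccccc5)c(OCc5ccccc5)c(OCc5ccccc5)c6)c2c(OCc5ccccc5)cc(OCc5ccccc5)c([C@H]3c4c(OCc5ccccc5)cc(OCc5ccccc5)cc4O[C@H](c6cc(OCc5ccccc5)c(OCc5ccccc5)c(OCc5ccccc5)c6)[C@@H]3OCc5ccccc5)c2O[C@@H]1c6cc(OCc5ccccc5)c(OCc5ccccc5)c(OCc5ccccc5)c6)c7cc(OCc5ccccc5)c(OCc5ccccc5)c(OCc5ccccc5)c7 | intermediate (not isolated)
39 | cyclohexa-2,4-dienone from 6π closure of 38 | O=C(O[C@@H]1[C@@H](C8=C(O[Si](C(C)C)(C(C)C)C(C)C)C=C(OCc5ccccc5)C(C[C@@H](OCc5ccccc5)[C@@H](O[Si](C)(C)C(C)(C)C)c6cc(OCc5ccccc5)c(OCc5ccccc5)c(OCc5ccccc5)c6)C8=O)c2c(OCc5ccccc5)cc(OCc5ccccc5)c([C@H]3c4c(OCc5ccccc5)cc(OCc5ccccc5)cc4O[C@H](c6cc(OCc5ccccc5)c(OCc5ccccc5)c(OCc5ccccc5)c6)[C@@H]3OCc5ccccc5)c2O[C@@H]1c6cc(OCc5ccccc5)c(OCc5ccccc5)c(OCc5ccccc5)c6)c7cc(OCc5ccccc5)c(OCc5ccccc5)c(OCc5ccccc5)c7 | intermediate (not isolated)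
40 | trimer precursor with new bottom ring A (C8a–OH, C7–OSi(iPr)3, C5–OBn, open erythro chain with C2–OSiMe2t-Bu and C3–OBn at C4a) | O=C(O[C@@H]1[C@@H](c8c(O[Si](C(C)C)(C(C)C)C(C)C)cc(OCc5ccccc5)c(C[C@@H](OCc5ccccc5)[C@@H](O[Si](C)(C)C(C)(C)C)c6cc(OCc5ccccc5)c(OCc5ccccc5)c(OCc5ccccc5)c6)c8O)c2c(OCc5ccccc5)cc(OCc5ccccc5)c([C@H]3c4c(OCc5ccccc5)cc(OCc5ccccc5)cc4O[C@H](c6cc(OCc5ccccc5)c(OCc5ccccc5)c(OCc5ccccc5)c6)[C@@H]3OCc5ccccc5)c2O[C@@H]1c6cc(OCc5ccccc5)c(OCc5ccccc5)c(OCc5ccccc5)c6)c7cc(OCc5ccccc5)c(OCc5ccccc5)c(OCc5ccccc5)c7 | intermediate (key-step product)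
41 | triol: 40 without both silyl groups (C7–OH, C8a–OH, benzylic C2–OH) | O=C(O[C@@H]1[C@@H](c8c(O)cc(OCc5ccccc5)c(C[C@@H](OCc5ccccc5)[C@@H](O)c6cc(OCc5ccccc5)c(OCc5ccccc5)c(OCc5ccccc5)c6)c8O)c2c(OCc5ccccc5)cc(OCc5ccccc5)c([C@H]3c4c(OCc5ccccc5)cc(OCc5ccccc5)cc4O[C@H](c6cc(OCc5ccccc5)c(OCc5ccccc5)c(OCc5ccccc5)c6)[C@@H]3OCc5ccccc5)c2O[C@@H]1c6cc(OCc5ccccc5)c(OCc5ccccc5)c(OCc5ccccc5)c6)c7cc(OCc5ccccc5)c(OCc5ccccc5)c(OCc5ccccc5)c7 | intermediate
42 | nonadeca-O-benzyl trimer with free bottom C7–OH (all units 2,3-cis, both interflavan bonds 4β→8) | O=C(O[C@@H]1[C@@H](c8c(O)cc(OCc5ccccc5)c9c8O[C@H](c6cc(OCc5ccccc5)c(OCc5ccccc5)c(OCc5ccccc5)c6)[C@H](OCc5ccccc5)C9)c2c(OCc5ccccc5)cc(OCc5ccccc5)c([C@H]3c4c(OCc5ccccc5)cc(OCc5ccccc5)cc4O[C@H](c6cc(OCc5ccccc5)c(OCc5ccccc5)c(OCc5ccccc5)c6)[C@@H]3OCc5ccccc5)c2O[C@@H]1c6cc(OCc5ccccc5)c(OCc5ccccc5)c(OCc5ccccc5)c6)c7cc(OCc5ccccc5)c(OCc5ccccc5)c(OCc5ccccc5)c7 | intermediate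
43 | epigallocatechin-(4β→8)-epigallocatechin 3-O-gallate-(4β→8)-epigallocatechin (CNP0278699.1) | O=C(O[C@@H]1[C@@H](c2c(O)cc(O)c3c2O[C@H](c2cc(O)c(O)c(O)c2)[C@H](O)C3)c2c(O)cc(O)c([C@H]3c4c(O)cc(O)cc4O[C@H](c4cc(O)c(O)c(O)c4)[C@@H]3O)c2O[C@@H]1c1cc(O)c(O)c(O)c1)c1cc(O)c(O)c(O)c1 | target

## Step count and risks

Total: 24 steps. Longest linear sequence: 13 steps (14 → 43 through steps 10–17, 20 and 21–24). The branch from 1 to 43 through steps 1–4, 7–9 and 21–24 has 11 steps.

Step 21 (key step). The most likely failure is a slow [2+2] step: the ynol carbon that must bond to the ketene carries the branched C4 of the middle unit, next to an axial gallate. The vinylketene would then dimerise or be trapped elsewhere, while the 3-alkoxy group raises the temperature needed to open the cyclobutenone and the siloxyalkyne degrades thermally. Capture of the ketene adduct at the vinylogous carbon, giving the wrong substitution pattern, is a smaller risk. Fallback: abandon the de novo ring A and couple the natural units classically. Starting from 5 and 7, Me3SiOTf-catalysed coupling with 7 in excess gives the perbenzylated epigallocatechin gallate-(4β→8)-epigallocatechin dimer F1. A second coupling of F1 with 8 at C8 of its gallate-bearing unit gives the fully benzylated trimer F2, and hydrogenolysis over Pd(OH)2/C returns to the route at 43. This path accepts the C6/C8 selectivity problem that the benzannulation was chosen to avoid.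

Step 9. The ester may not survive the oxidation: lithium tert-butyl peroxide or the ynolate can add to the gallate carbonyl and transfer or cleave the acyl group. Fallback: keep the ester out of the oxidation. Starting from 9, NaOMe in MeOH/THF removes the gallate and the C-silyl group together to give the alkynol F3. F3 is treated with LiN(SiMe3)2 (3 equiv) and t-BuOOH, and the ynolate oxygen is silylated with iPr3SiCl, which leaves the hindered C3 alkoxide free. The alkoxide is then acylated in the same flask with 3,4,5-tris(benzyloxy)benzoyl chloride (made from 3 with oxalyl chloride), which returns to the route at 13.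

Step 4. The ionised C4 may be held by the neighbouring gallate as an acyloxonium ion, so that alkynyl transfer becomes slow and C8 of a second molecule captures the cation (oligomerisation). Fallback: put the alkyne in before the ester. Starting from 2, DDQ and 2-ethoxyethanol give the 3-hydroxy C4 ether F4. The same trifluoroborate/BF3·OEt2 substitution gives the 4β-alkynyl alcohol F5, and Steglich esterification with 3 (DCC, DMAP) returns to the route at 6.

Step 20. Benzyloxyethyne can be lost by sigmatropic rearrangement or polymerisation before it meets the ketene, and the aldoketene can dimerise. Fallback: use the stable ethoxyethyne in the cycloaddition. Starting from 27 (through 33 and 34 as before), this gives the 3-ethoxycyclobutenone F6. Acid-catalysed vinylogous transetherification with benzyl alcohol (pyridinium p-toluenesulfonate, toluene, removal of ethanol) keeps the double bond in place and returns to the route at 35.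

Step 23. The benzylic alkoxyphosphonium ion may ionise, which would erode the inversion at C2 or lead to elimination, or the hindered phenol may react too slowly and the hydrazide is alkylated instead. Fallback: a base-mediated closure through a sulfonate with only one phenol present. Starting from 40, HF·pyridine removes only the alkyl silyl ether to give the diol F7, which keeps the aryl triisopropylsilyl ether. NaH (2.2 equiv) and 1-(p-toluenesulfonyl)imidazole sulfonylate the more nucleophilic alkoxide to the tosylate F8, which the C8a phenoxide displaces with inversion in the same flask to give the 7-O-silyl flavan F9. Bu4NF then returns to the route at 42.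

## Further compounds

F1 | step 21 | octa-O-benzyl-epigallocatechin 3-O-gallate-(4β→8)-hexa-O-benzyl-epigallocatechin | O=C(O[C@@H]1[C@@H](c8c(OCc5ccccc5)cc(OCc5ccccc5)c9c8O[C@H](c6cc(OCc5ccccc5)c(OCc5ccccc5)c(OCc5ccccc5)c6)[C@H](OCc5ccccc5)C9)c2c(OCc5ccccc5)cc(OCc5ccccc5)cc2O[C@@H]1c6cc(OCc5ccccc5)c(OCc5ccccc5)c(OCc5ccccc5)c6)c7cc(OCc5ccccc5)c(OCc5ccccc5)c(OCc5ccccc5)c7
F2 | step 21 | icosa-O-benzyl trimer (42 with the bottom C7 oxygen benzylated) | O=C(O[C@@H]1[C@@H](c8c(OCc5ccccc5)cc(OCc5ccccc5)c9c8O[C@H](c6cc(OCc5ccccc5)c(OCc5ccccc5)c(OCc5ccccc5)c6)[C@H](OCc5ccccc5)C9)c2c(OCc5ccccc5)cc(OCc5ccccc5)c([C@H]3c4c(OCc5ccccc5)cc(OCc5ccccc5)cc4O[C@H](c6cc(OCc5ccccc5)c(OCc5ccccc5)c(OCc5ccccc5)c6)[C@@H]3OCc5ccccc5)c2O[C@@H]1c6cc(OCc5ccccc5)c(OCc5ccccc5)c(OCc5ccccc5)c6)c7cc(OCc5ccccc5)c(OCc5ccccc5)c(OCc5ccccc5)c7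
F3 | step 9 | hexa-O-benzyl-epigallocatechin-(4β→8)-(4β-ethynyl-penta-O-benzyl-epigallocatechin) with free 3-OH on the alkynyl unit | O[C@@H]1[C@@H](C#C)c2c(OCc5ccccc5)cc(OCc5ccccc5)c([C@H]3c4c(OCc5ccccc5)cc(OCc5ccccc5)cc4O[C@H](c6cc(OCc5ccccc5)c(OCc5ccccc5)c(OCc5ccccc5)c6)[C@@H]3OCc5ccccc5)c2O[C@@H]1c6cc(OCc5ccccc5)c(OCc5ccccc5)c(OCc5ccccc5)c6
F4 | step 4 | 4β-(2-ethoxyethoxy)-5,7,3′,4′,5′-penta-O-benzyl-epigallocatechin (free 3-OH) | CCOCCO[C@H]1c2c(OCc5ccccc5)cc(OCc5ccccc5)cc2O[C@H](c6cc(OCc5ccccc5)c(OCc5ccccc5)c(OCc5ccccc5)c6)[C@@H]1O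
F5 | step 4 | 4β-[(trimethylsilyl)ethynyl]-5,7,3′,4′,5′-penta-O-benzyl-epigallocatechin (free 3-OH) | O[C@@H]1[C@@H](C#C[Si](C)(C)C)c2c(OCc5ccccc5)cc(OCc5ccccc5)cc2O[C@@H]1c6cc(OCc5ccccc5)c(OCc5ccccc5)c(OCc5ccccc5)c6
F6 | step 20 | 3-ethoxy-4-[(2R,3S)-2-(benzyloxy)-3-[(tert-butyldimethylsilyl)oxy]-3-[3,4,5-tris(benzyloxy)phenyl]propyl]cyclobut-2-en-1-one | O=C1C=C(OCC)C1C[C@@H](OCc5ccccc5)[C@@H](O[Si](C)(C)C(C)(C)C)c6cc(OCc5ccccc5)c(OCc5ccccc5)c(OCc5ccccc5)c6
F7 | step 23 | 40 without the tert-butyldimethylsilyl group (C2–OH and C8a–OH free, C7–OSi(iPr)3 kept) | O=C(O[C@@H]1[C@@H](c8c(O[Si](C(C)C)(C(C)C)C(C)C)cc(OCc5ccccc5)c(C[C@@H](OCc5ccccc5)[C@@H](O)c6cc(OCc5ccccc5)c(OCc5ccccc5)c(OCc5ccccc5)c6)c8O)c2c(OCc5ccccc5)cc(OCc5ccccc5)c([C@H]3c4c(OCc5ccccc5)cc(OCc5ccccc5)cc4O[C@H](c6cc(OCc5ccccc5)c(OCc5ccccc5)c(OCc5ccccc5)c6)[C@@H]3OCc5ccccc5)c2O[C@@H]1c6cc(OCc5ccccc5)c(OCc5ccccc5)c(OCc5ccccc5)c6)c7cc(OCc5ccccc5)c(OCc5ccccc5)c(OCc5ccccc5)c7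
F8 | step 23 | C2 p-toluenesulfonate of F7 | O=C(O[C@@H]1[C@@H](c8c(O[Si](C(C)C)(C(C)C)C(C)C)cc(OCc5ccccc5)c(C[C@@H](OCc5ccccc5)[C@@H](OS(=O)(=O)c9ccc(C)cc9)c6cc(OCc5ccccc5)c(OCc5ccccc5)c(OCc5ccccc5)c6)c8O)c2c(OCc5ccccc5)cc(OCc5ccccc5)c([C@H]3c4c(OCc5ccccc5)cc(OCc5ccccc5)cc4O[C@H](c6cc(OCc5ccccc5)c(OCc5ccccc5)c(OCc5ccccc5)c6)[C@@H]3OCc5ccccc5)c2O[C@@H]1c6cc(OCc5ccccc5)c(OCc5ccccc5)c(OCc5ccccc5)c6)c7cc(OCc5ccccc5)c(OCc5ccccc5)c(OCc5ccccc5)c7
F9 | step 23 | 7-O-triisopropylsilyl ether of 42 | O=C(O[C@@H]1[C@@H](c8c(O[Si](C(C)C)(C(C)C)C(C)C)cc(OCc5ccccc5)c9c8O[C@H](c6cc(OCc5ccccc5)c(OCc5ccccc5)c(OCc5ccccc5)c6)[C@H](OCc5ccccc5)C9)c2c(OCc5ccccc5)cc(OCc5ccccc5)c([C@H]3c4c(OCc5ccccc5)cc(OCc5ccccc5)cc4O[C@H](c6cc(OCc5ccccc5)c(OCc5ccccc5)c(OCc5ccccc5)c6)[C@@H]3OCc5ccccc5)c2O[C@@H]1c6cc(OCc5ccccc5)c(OCc5ccccc5)c(OCc5ccccc5)c6)c7cc(OCc5ccccc5)c(OCc5ccccc5)c(OCc5ccccc5)c7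
A1 | alternative 1 | bottom-unit chroman joined at C8 to the carbinol carbon of the methoxymethyl-protected salicyl fragment that carries the top unit (carbinol epimers) | OC(c2c(OCc5ccccc5)cc(OCc5ccccc5)c3c2O[C@H](c6cc(OCc5ccccc5)c(OCc5ccccc5)c(OCc5ccccc5)c6)[C@H](OCc5ccccc5)C3)c2c(OCc5ccccc5)cc(OCc5ccccc5)c([C@H]3c4c(OCc5ccccc5)cc(OCc5ccccc5)cc4O[C@H](c6cc(OCc5ccccc5)c(OCc5ccccc5)c(OCc5ccccc5)c6)[C@@H]3OCc5ccccc5)c2OCOC
A2 | alternative 2 | middle–bottom dimer gallate carrying at C8 of the middle unit a 5,7-bis(benzyloxy)chroman-2-ol joined through C4 (lactol anomers) | O=C(O[C@@H]1[C@@H](c2c(OCc5ccccc5)cc(OCc5ccccc5)c3c2O[C@H](c6cc(OCc5ccccc5)c(OCc5ccccc5)c(OCc5ccccc5)c6)[C@H](OCc5ccccc5)C3)c2c(OCc5ccccc5)cc(OCc5ccccc5)c([C@H]3c4c(OCc5ccccc5)cc(OCc5ccccc5)cc4OC(O)C3)c2O[C@@H]1c6cc(OCc5ccccc5)c(OCc5ccccc5)c(OCc5ccccc5)c6)c7cc(OCc5ccccc5)c(OCc5ccccc5)c(OCc5ccccc5)c7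
A3 | alternative 2 | 3,5-bis(benzyloxy)phenol | Oc1cc(OCc2ccccc2)cc(OCc2ccccc2)c1
A4 | alternative 3 | benzyl-protected trimer gallate with free 3-OH and a C6 bromide on the bottom unit | O=C(O[C@@H]1[C@@H](c2c(OCc5ccccc5)c(Br)c(OCc5ccccc5)c3c2O[C@H](c6cc(OCc5ccccc5)c(OCc5ccccc5)c(OCc5ccccc5)c6)[C@H](O)C3)c2c(OCc5ccccc5)cc(OCc5ccccc5)c([C@H]3c4c(OCc5ccccc5)cc(OCc5ccccc5)cc4O[C@H](c6cc(OCc5ccccc5)c(OCc5ccccc5)c(OCc5ccccc5)c6)[C@@H]3OCc5ccccc5)c2O[C@@H]1c6cc(OCc5ccccc5)c(OCc5ccccc5)c(OCc5ccccc5)c6)c7cc(OCc5ccccc5)c(OCc5ccccc5)c(OCc5ccccc5)c7
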